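**Retrosynthetic overview**

1. Ring D is opened at the C1–O(C21) ester (macrolactonisation last). The 15Z alkene is traced to a C15≡C16 alkyne (semihydrogenation) and C16–C17 to an asymmetric alkynylation of a C17–C21 β-chloro enal, whose 18E geometry is locked earlier in that branch by a temporary six-membered lactone.
2. Rings B and C are disconnected together: N–C22, C5–N and C2=C3 are made in one flask, in which a ring A amine carrying a masked C5=C4–C3 enal is joined to ethyl 2-(diethoxyphosphoryl)acrylate (aza-Michael addition, unmasking, then an aza-Michael/Horner–Wadsworth–Emmons domino).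
3. Enabling feature: in ring C the nitrogen is β to the ester-bearing C2 through C22 (a β-amino ester) and, once C2=C3 is cut to a C3 aldehyde, β to C3 through C5–C4 (a β-amino aldehyde). Both N–C bonds are therefore conjugate additions, and C2=C3 is the olefination of that aldehyde by a C2 phosphonate carbanion.
4. Ring A with C9, C13 and C14 comes from 1-nitrocyclopentene: amine-catalysed Michael addition of propanal (C13, C14), nitro-Michael addition to acrolein (quaternary C9; the nitro group is the masked nitrogen), then two Wittig homologations to the masked enal.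
5. Order of ring formation: ring A is bought, rings B and C form in the same operation, ring D forms last; the dioxolane and the lactone are temporary rings that the route removes.

Key step: step 7

Remark: the target is taken exactly as drawn (5R,9S,13R,14S,17R; 15Z alkene; 18E chloroalkene, that is C17 and C20 cis). Atoms are numbered C1 (lactone C=O), C2=C3, C4, C5 (NCH), C6–C8, C9 (spiro), C10–C12, C13, C14 (CHMe), C15=C16, C17 (CHOH), C18=C19(Cl), C20, C21 (OCH2), C22 (NCH2); ring A is the cyclopentane, B the piperidine, C the tetrahydropyridine, D the macrolactone. 1-Nitrocyclopent-1-ene, ethyl 2-(diethoxyphosphoryl)acrylate and dihydro-2H-pyran-2,4(3H)-dione are assumed to be catalogue compounds.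

**Route**

Step 1
Reactants: 1 1-nitrocyclopent-1-ene; 2 propanal
Product: 3 (2R)-2-[(1R,2S)-2-nitrocyclopentyl]propanal
Conditions: (S)-α,α-diphenylprolinol trimethylsilyl ether (20 mol %), 4-nitrophenol (20 mol %), 2 (3 equiv), toluene, 0 °C → rt
Reagents that add atoms: none
Why: Enamine-catalysed Michael addition of an aldehyde to a nitroalkene with a diarylprolinol silyl ether: the E-enamine of propanal, shielded on one face by the diphenyl(silyloxy)methyl group, adds to C13 through the usual synclinal transition state, so that 13R and 14R (syn) are set by the catalyst, while the nitro-bearing C9 remains epimerisable (trans shown) and is set only in step 3.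

Step 2
Reactants: 3 (2R)-2-[(1R,2S)-2-nitrocyclopentyl]propanal
Product: 4 (1R,2S)-1-[(2R)-but-3-yn-2-yl]-2-nitrocyclopentane
Conditions: dimethyl (1-diazo-2-oxopropyl)phosphonate (1.3 equiv), K2CO3 (2 equiv), MeOH, 0 °C → rt
Reagents that add atoms: dimethyl (1-diazo-2-oxopropyl)phosphonate, CC(=O)C(=[N+]=[N-])P(=O)(OC)OC
Why: The Ohira–Bestmann variant of the Seyferth–Gilbert homologation turns the aldehyde into the terminal alkyne under K2CO3/MeOH at 0 °C, conditions mild enough that the α-stereocentre C14 should be retained, while C9 merely equilibrates through its nitronate.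

Step 3
Reactants: 4 (1R,2S)-1-[(2R)-but-3-yn-2-yl]-2-nitrocyclopentane; 5 acrolein
Product: 6 3-[(1S,2R)-2-[(2R)-but-3-yn-2-yl]-1-nitrocyclopentyl]propanal
Conditions: 5 (1.5 equiv), 1,1,3,3-tetramethylguanidine (10 mol %), MeCN, −20 → 0 °C
Reagents that add atoms: none
Why: Base-catalysed nitro-Michael addition: the planar C9 nitronate is attacked by acrolein on the face opposite the neighbouring C13 but-3-yn-2-yl branch, so the new C9–C8 bond is trans to C14 and the nitro group, the future ring nitrogen, ends cis to it, as in the target (substrate control).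

Step 4
Reactants: 6 3-[(1S,2R)-2-[(2R)-but-3-yn-2-yl]-1-nitrocyclopentyl]propanal
Product: 8 4-[(1S,2R)-2-[(2R)-but-3-yn-2-yl]-1-nitrocyclopentyl]butanal, via enol ether 7 (not isolated)
Conditions: Ph3P(CH2OMe)Cl (1.5 equiv), KN(SiMe3)2 (1.4 equiv), THF, −78 → 0 °C; then 2 M aq. HCl, THF, rt
Reagents that add atoms: (methoxymethyl)triphenylphosphonium chloride, [Cl-].COC[P+](c1ccccc1)(c1ccccc1)c1ccccc1; water, O
Why: Wittig methoxymethylenation and acid hydrolysis of the enol ether is the standard one-carbon homologation of an aldehyde and touches no stereocentre, C9 being quaternary.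

Step 5
Reactants: 8 4-[(1S,2R)-2-[(2R)-but-3-yn-2-yl]-1-nitrocyclopentyl]butanal
Product: 9 2-[5-[(1S,2R)-2-[(2R)-but-3-yn-2-yl]-1-nitrocyclopentyl]pent-1-enyl]-1,3-dioxolane (E/Z mixture)
Conditions: (1,3-dioxolan-2-ylmethyl)triphenylphosphonium bromide (1.4 equiv), t-BuOK (1.3 equiv), THF, 0 °C → rt
Reagents that add atoms: (1,3-dioxolan-2-ylmethyl)triphenylphosphonium bromide, [Br-].C(C1OCCO1)[P+](c1ccccc1)(c1ccccc1)c1ccccc1
Why: Wittig olefination with the dioxolanylmethyl ylide adds C4 and C3 as a vinyl dioxolane, a masked enal whose E/Z ratio is irrelevant because later acid hydrolysis gives the E-enal, and which hides the aldehyde during nitro reduction.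

Step 6
Reactants: 9 2-[5-[(1S,2R)-2-[(2R)-but-3-yn-2-yl]-1-nitrocyclopentyl]pent-1-enyl]-1,3-dioxolane
Product: 10 (1S,2R)-2-[(2R)-but-3-yn-2-yl]-1-[5-(1,3-dioxolan-2-yl)pent-4-enyl]cyclopentan-1-amine
Conditions: LiAlH4 (3 equiv), THF, 0 → 60 °C; then H2O, aq. NaOH
Reagents that add atoms: none
Why: Hydride reduction of a tertiary aliphatic nitro group to the primary amine by LiAlH4, with C9 untouched because no bond to it is broken, while the acetal, the isolated alkene and the (merely deprotonated) terminal alkyne should survive.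

Step 7
Reactants: 10 (1S,2R)-2-[(2R)-but-3-yn-2-yl]-1-[5-(1,3-dioxolan-2-yl)pent-4-enyl]cyclopentan-1-amine; 11 ethyl 2-(diethoxyphosphoryl)prop-2-enoate
Product: 15 ethyl 2'-[(2R)-but-3-yn-2-yl]-1,2,3,6,9,9a-hexahydrospiro[quinolizine-4,1'-cyclopentane]-7-carboxylate (5R,9S,13R,14R), via aminophosphonate 12 (not isolated), via enal 13 (not isolated), via amino aldehyde 14 (not isolated)
Conditions: 11 (1.05 equiv), EtOH, rt; then 2 M aq. HCl, THF, rt; evaporate; then LiCl (5 equiv), DBU (6 equiv), MeCN (0.01 M), 0 °C → rt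
Reagents that add atoms: none
Why: Amine 10 adds to the doubly activated alkene of 11 (N–C22), aqueous HCl unmasks the enal while the ammonium ion is inert, and on addition of LiCl/DBU the free secondary amine adds to C5 of the enal to give β-amino aldehyde 14, whose lithium-chelated C2 phosphonate carbanion attacks the C3 aldehyde and eliminates diethyl phosphate. The closest known reaction types are the tandem hetero- or carba-Michael/intramolecular Horner–Wadsworth–Emmons annulations of 2-phosphonoacrylates (cyclohexene-, dihydrofuran- and pyrroline-carboxylates) and the conjugate cyclisation of amines onto unsaturated carbonyl groups that gives 2,6-cis piperidines on 6-azaspiro[4.5]decanes. Ring B closes by 6-exo-trig conjugate addition of nitrogen, and ring C by 6-exo-trig addition of the carbanion to C=O followed by syn-elimination, which can only give the endocyclic C2=C3 enoate. C5 is controlled by the C9 spiro centre: the reversible aza-Michael step passes through the chair in which the CH2CHO arm is equatorial and cis to the equatorial, more substituted C13 arm of ring A (C10 axial), which gives 5R. The step needs conjugate addition to win over carbonyl condensation (the α-tertiary secondary amine cannot form an imine and the 6-exo closure is fast) and intramolecular olefination to win over intermolecular (six-membered transition state, dilution); the two C2 epimers of 12 converge because C2 becomes sp2.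

Step 8
Reactants: 16 dihydro-2H-pyran-2,4(3H)-dione
Product: 17 4-chloro-5,6-dihydro-2H-pyran-2-one
Conditions: (COCl)2 (1.2 equiv), DMF (cat.), CH2Cl2, 0 °C → rt
Reagents that add atoms: oxalyl chloride, ClC(=O)C(=O)Cl
Why: Vilsmeier-type conversion of a cyclic 1,3-dicarbonyl (vinylogous acid) into the vinylogous acid chloride; the six-membered lactone holds C17 and C20 cis on the C18=C19 bond, so the 18E geometry is locked here by a temporary ring.

Step 9
Reactants: 17 4-chloro-5,6-dihydro-2H-pyran-2-one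
Product: 18 (2E)-3-chloro-5-hydroxy-N-methoxy-N-methylpent-2-enamide
Conditions: MeNH(OMe)·HCl (2 equiv), AlMe3 (2 equiv), CH2Cl2, 0 °C; then 17, −20 → 0 °C; aqueous work-up
Reagents that add atoms: N,O-dimethylhydroxylamine hydrochloride, CNOC.Cl
Why: Weinreb aminolysis of a lactone with the aluminium amide from AlMe3 and MeNH(OMe)·HCl, which transfers nitrogen to the aluminium-bound carbonyl carbon while the ring-locked s-trans enoate keeps C19 out of reach, so the ring opens to the hydroxy amide with the E geometry inherited from the lactone.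

Step 10
Reactants: 18 (2E)-3-chloro-5-hydroxy-N-methoxy-N-methylpent-2-enamide
Product: 19 (2E)-5-[tert-butyl(dimethyl)silyl]oxy-3-chloro-N-methoxy-N-methylpent-2-enamide
Conditions: tert-butyldimethylsilyl chloride (1.2 equiv), imidazole (2 equiv), DMF, 0 °C → rt
Reagents that add atoms: tert-butyldimethylsilyl chloride, CC(C)(C)[Si](C)(C)Cl
Why: Standard silylation of a primary alcohol with tert-butyldimethylsilyl chloride and imidazole, which also prevents relactonisation.

Step 11
Reactants: 19 (2E)-5-[tert-butyl(dimethyl)silyl]oxy-3-chloro-N-methoxy-N-methylpent-2-enamide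
Product: 20 (2E)-5-[tert-butyl(dimethyl)silyl]oxy-3-chloropent-2-enal
Conditions: i-Bu2AlH (1.2 equiv), THF, −78 °C; aqueous work-up
Reagents that add atoms: none
Why: Reduction of a Weinreb amide with i-Bu2AlH stops at the chelated tetrahedral intermediate, which releases the aldehyde only on work-up, and attacks the carbonyl (1,2) of the enamide, so the E-β-chloro enal is obtained without over-reduction.

Step 12
Reactants: 15 ethyl 2'-[(2R)-but-3-yn-2-yl]-1,2,3,6,9,9a-hexahydrospiro[quinolizine-4,1'-cyclopentane]-7-carboxylate; 20 (2E)-5-[tert-butyl(dimethyl)silyl]oxy-3-chloropent-2-enal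
Product: 21 ethyl 2'-[(2R,5S,6E)-9-[tert-butyl(dimethyl)silyl]oxy-7-chloro-5-hydroxynon-6-en-3-yn-2-yl]-1,2,3,6,9,9a-hexahydrospiro[quinolizine-4,1'-cyclopentane]-7-carboxylate (5R,9S,13R)
Conditions: (R,R)-ProPhenol (20 mol %), Ph3P=O (40 mol %), Me2Zn (3 equiv), toluene, rt; then 20 (2 equiv), 0 °C
Reagents that add atoms: none
Why: Zinc–ProPhenol-catalysed asymmetric alkynylation of an α,β-unsaturated aldehyde: the alkynylzinc generated from 15 with Me2Zn is delivered inside the chiral dinuclear zinc complex to the Re face of 20, which sets 17S in 21 by reagent control (the ligand antipode is chosen for this face, (R,R) being the one expected), the remote C14 centre having no influence.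

Step 13
Reactants: 21 the propargylic alcohol of step 12
Product: 22 ethyl 2'-[(2S,3Z,5R,6E)-9-[tert-butyl(dimethyl)silyl]oxy-7-chloro-5-hydroxynona-3,6-dien-2-yl]-1,2,3,6,9,9a-hexahydrospiro[quinolizine-4,1'-cyclopentane]-7-carboxylate (5R,9S,13R)
Conditions: H2 (1 atm), Pd/CaCO3 poisoned with Pb(OAc)2, quinoline, EtOAc, rt
Reagents that add atoms: none
Why: Lindlar-type semihydrogenation adds H2 syn to the C15≡C16 alkyne on poisoned Pd to give the 15Z alkene and should spare the trisubstituted chloroalkene and the enoate; C14 and C17 keep their geometry and change descriptor (to 14S and 17R) only through the priority rules.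

Step 14
Reactants: 22 the Z-alkene silyl ether of step 13
Product: 23 ethyl 2'-[(2S,3Z,5R,6E)-7-chloro-5,9-dihydroxynona-3,6-dien-2-yl]-1,2,3,6,9,9a-hexahydrospiro[quinolizine-4,1'-cyclopentane]-7-carboxylate (5R,9S,13R)
Conditions: HF·pyridine, pyridine, THF, 0 °C → rt
Reagents that add atoms: none
Why: Fluoride-mediated desilylation with pyridine-buffered HF·pyridine removes the primary silyl ether without ionising the bis-allylic C17 alcohol.

Step 15
Reactants: 23 the diol ethyl ester of step 14
Product: 24 2'-[(2S,3Z,5R,6E)-7-chloro-5,9-dihydroxynona-3,6-dien-2-yl]-1,2,3,6,9,9a-hexahydrospiro[quinolizine-4,1'-cyclopentane]-7-carboxylic acid (5R,9S,13R; seco acid)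
Conditions: LiOH (5 equiv), THF/MeOH/H2O, rt; then 1 M HCl to pH 6
Reagents that add atoms: lithium hydroxide, [Li+].[OH-]
Why: Saponification of the ethyl enoate with LiOH, to which the non-conjugated chloroalkene and the allylic alcohol are inert, gives the seco acid as its zwitterion.

Step 16
Reactants: 24 the seco acid of step 15
Product: 25 the target macrolactone (5R,9S,13R,14S,15Z,17R,18E)
Conditions: 2-methyl-6-nitrobenzoic anhydride (1.5 equiv), DMAP (6 equiv), CH2Cl2 (1 mM, slow addition of 24), rt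
Reagents that add atoms: none
Why: Shiina macrolactonisation (mixed anhydride with 2-methyl-6-nitrobenzoic anhydride, acyl transfer by DMAP, high dilution) closes fifteen-membered ring D at the unhindered primary C21 hydroxyl, because the secondary bis-allylic C17 hydroxyl could only close a strained eleven-membered ring.

**Compound list**

1 | 1-nitrocyclopent-1-ene | O=[N+]([O-])C1=CCCC1 | starting material
2 | propanal | CCC=O | starting material
3 | (2R)-2-[(1R,2S)-2-nitrocyclopentyl]propanal (trans shown; C9 epimerisable) | O=C[C@H](C)[C@H]1CCC[C@@H]1[N+](=O)[O-] | intermediate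
4 | (1R,2S)-1-[(2R)-but-3-yn-2-yl]-2-nitrocyclopentane | C#C[C@H](C)[C@H]1CCC[C@@H]1[N+](=O)[O-] | intermediate
5 | acrolein | C=CC=O | starting material
6 | 3-[(1S,2R)-2-[(2R)-but-3-yn-2-yl]-1-nitrocyclopentyl]propanal | O=CCC[C@]1(CCC[C@@H]1[C@@H](C)C#C)[N+](=O)[O-] | intermediate
7 | (1S,2R)-2-[(2R)-but-3-yn-2-yl]-1-(4-methoxybut-3-enyl)-1-nitrocyclopentane (E/Z mixture) | COC=CCC[C@]1(CCC[C@@H]1[C@@H](C)C#C)[N+](=O)[O-] | intermediate
8 | 4-[(1S,2R)-2-[(2R)-but-3-yn-2-yl]-1-nitrocyclopentyl]butanal | O=CCCC[C@]1(CCC[C@@H]1[C@@H](C)C#C)[N+](=O)[O-] | intermediate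
9 | 2-[5-[(1S,2R)-2-[(2R)-but-3-yn-2-yl]-1-nitrocyclopentyl]pent-1-enyl]-1,3-dioxolane (E/Z mixture) | O1CCOC1C=CCCC[C@]2(CCC[C@@H]2[C@@H](C)C#C)[N+](=O)[O-] | intermediate
10 | (1S,2R)-2-[(2R)-but-3-yn-2-yl]-1-[5-(1,3-dioxolan-2-yl)pent-4-enyl]cyclopentan-1-amine (E/Z mixture) | O1CCOC1C=CCCC[C@]2(CCC[C@@H]2[C@@H](C)C#C)N | intermediate
11 | ethyl 2-(diethoxyphosphoryl)prop-2-enoate | C=C(C(=O)OCC)P(=O)(OCC)OCC | starting material
12 | ethyl 3-[[(1S,2R)-2-[(2R)-but-3-yn-2-yl]-1-[5-(1,3-dioxolan-2-yl)pent-4-enyl]cyclopentyl]amino]-2-(diethoxyphosphoryl)propanoate (C2 epimers) | O1CCOC1C=CCCC[C@]2(CCC[C@@H]2[C@@H](C)C#C)NCC(C(=O)OCC)P(=O)(OCC)OCC | intermediate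
13 | ethyl 3-[[(1S,2R)-2-[(2R)-but-3-yn-2-yl]-1-[(4E)-6-oxohex-4-enyl]cyclopentyl]amino]-2-(diethoxyphosphoryl)propanoate (held as its hydrochloride until the base is added) | O=C/C=C/CCC[C@]1(CCC[C@@H]1[C@@H](C)C#C)NCC(C(=O)OCC)P(=O)(OCC)OCC | intermediate
14 | ethyl 3-[(1R,5S,7R)-1-[(2R)-but-3-yn-2-yl]-7-(2-oxoethyl)-6-azaspiro[4.5]decan-6-yl]-2-(diethoxyphosphoryl)propanoate | O=CC[C@H]1CCC[C@]2(CCC[C@@H]2[C@@H](C)C#C)N1CC(C(=O)OCC)P(=O)(OCC)OCC | intermediate
15 | ethyl 2'-[(2R)-but-3-yn-2-yl]-1,2,3,6,9,9a-hexahydrospiro[quinolizine-4,1'-cyclopentane]-7-carboxylate (5R,9S,13R,14R) | CCOC(=O)C1=CC[C@H]2CCC[C@]3(CCC[C@@H]3[C@@H](C)C#C)N2C1 | intermediate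
16 | dihydro-2H-pyran-2,4(3H)-dione | O=C1CC(=O)CCO1 | starting material
17 | 4-chloro-5,6-dihydro-2H-pyran-2-one | O=C1C=C(Cl)CCO1 | intermediate
18 | (2E)-3-chloro-5-hydroxy-N-methoxy-N-methylpent-2-enamide | CON(C)C(=O)/C=C(/Cl)CCO | intermediate
19 | (2E)-5-[tert-butyl(dimethyl)silyl]oxy-3-chloro-N-methoxy-N-methylpent-2-enamide | CON(C)C(=O)/C=C(/Cl)CCO[Si](C)(C)C(C)(C)C | intermediate
20 | (2E)-5-[tert-butyl(dimethyl)silyl]oxy-3-chloropent-2-enal | O=C/C=C(/Cl)CCO[Si](C)(C)C(C)(C)C | intermediate
21 | ethyl 2'-[(2R,5S,6E)-9-[tert-butyl(dimethyl)silyl]oxy-7-chloro-5-hydroxynon-6-en-3-yn-2-yl]-1,2,3,6,9,9a-hexahydrospiro[quinolizine-4,1'-cyclopentane]-7-carboxylate | CCOC(=O)C1=CC[C@H]2CCC[C@]3(CCC[C@@H]3[C@@H](C)C#C[C@@H](O)/C=C(/Cl)CCO[Si](C)(C)C(C)(C)C)N2C1 | intermediate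
22 | ethyl 2'-[(2S,3Z,5R,6E)-9-[tert-butyl(dimethyl)silyl]oxy-7-chloro-5-hydroxynona-3,6-dien-2-yl]-1,2,3,6,9,9a-hexahydrospiro[quinolizine-4,1'-cyclopentane]-7-carboxylate | CCOC(=O)C1=CC[C@H]2CCC[C@]3(CCC[C@@H]3[C@@H](C)/C=C\[C@@H](O)/C=C(/Cl)CCO[Si](C)(C)C(C)(C)C)N2C1 | intermediate
23 | ethyl 2'-[(2S,3Z,5R,6E)-7-chloro-5,9-dihydroxynona-3,6-dien-2-yl]-1,2,3,6,9,9a-hexahydrospiro[quinolizine-4,1'-cyclopentane]-7-carboxylate | CCOC(=O)C1=CC[C@H]2CCC[C@]3(CCC[C@@H]3[C@@H](C)/C=C\[C@@H](O)/C=C(/Cl)CCO)N2C1 | intermediate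
24 | 2'-[(2S,3Z,5R,6E)-7-chloro-5,9-dihydroxynona-3,6-dien-2-yl]-1,2,3,6,9,9a-hexahydrospiro[quinolizine-4,1'-cyclopentane]-7-carboxylic acid (seco acid) | OC(=O)C1=CC[C@H]2CCC[C@]3(CCC[C@@H]3[C@@H](C)/C=C\[C@@H](O)/C=C(/Cl)CCO)N2C1 | intermediate
25 | target macrolactone (5R,9S,13R,14S,15Z,17R,18E) | C[C@H]1/C=C\[C@@H](O)/C=C(/Cl)CCOC(=O)C2=CC[C@H]3CCC[C@]4(CCC[C@H]14)N3C2 | target

**Step count and risk**

Total step count: 16. Longest linear sequence: 12 steps (steps 1–7, then 12–16); aldehyde 20 is made in a 4-step branch (steps 8–11).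

Steps most likely to fail:

1. Step 7. After unmasking, the amino enal may condense intermolecularly, the phosphonoacrylate unit may be lost again by retro-aza-Michael elimination before the olefination, or facial control in the C5–N closure may be insufficient once nitrogen already carries C22. The fallback sets out from 8 and returns to the route at 15, building rings B and C stepwise at the ester level. Aldehyde 8 undergoes Wittig reaction with methyl (triphenylphosphoranylidene)acetate to give methyl (2E)-6-[(1S,2R)-2-[(2R)-but-3-yn-2-yl]-1-nitrocyclopentyl]hex-2-enoate F1. Zn/AcOH reduces the nitro group, and the free primary amine closes ring B by conjugate addition to the enoate, giving methyl 2-[(1R,5S,7R)-1-[(2R)-but-3-yn-2-yl]-6-azaspiro[4.5]decan-7-yl]acetate F2. Claisen condensation with the lithium enolate of ethyl acetate (LiN(SiMe3)2, THF) gives ethyl 4-[(1R,5S,7R)-1-[(2R)-but-3-yn-2-yl]-6-azaspiro[4.5]decan-7-yl]-3-oxobutanoate F3. Aqueous formaldehyde closes ring C by an intramolecular Mannich reaction to the bicyclic β-keto ester F4. NaBH4 gives the β-hydroxy ester F5, and mesylation to the mesylate F6 followed by elimination with DBU gives 15.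

2. Step 12. The complex alkyne used as limiting reagent may convert poorly, the alkynyl transfer may show poor or reversed facial selectivity, or the contra-thermodynamic E-β-chloro enal may isomerise or eliminate. The fallback sets out from 15 (with 19) and returns at 21. The acetylide of 15 (LiN(SiMe3)2, THF, −78 °C) is acylated with Weinreb amide 19 to give the ynone F7. Midland reduction with (S)-Alpine-Borane (B-isopinocampheyl-9-borabicyclo[3.3.1]nonane from (−)-α-pinene), in which the alkynyl group acts as the small substituent, then sets 17S and gives 21.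

3. Step 16. The free C17 hydroxyl may compete for the activated acid, or intermolecular esterification may outrun ring closure. The fallback sets out from 22 and returns at 25. Silylation with i-Pr3SiOTf/2,6-lutidine gives the C17 triisopropylsilyl ether F8. HF·pyridine removes only the primary silyl ether to give the C21 alcohol F9. LiOH gives the seco acid F10. The same Shiina conditions give the C17-silylated macrolactone F11, and Bu4NF cleaves the silyl ether to 25.

**Further compounds**

F1 | step 7 | methyl (2E)-6-[(1S,2R)-2-[(2R)-but-3-yn-2-yl]-1-nitrocyclopentyl]hex-2-enoate | COC(=O)/C=C/CCC[C@]1(CCC[C@@H]1[C@@H](C)C#C)[N+](=O)[O-]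
F2 | step 7 | methyl 2-[(1R,5S,7R)-1-[(2R)-but-3-yn-2-yl]-6-azaspiro[4.5]decan-7-yl]acetate | COC(=O)C[C@H]1CCC[C@]2(CCC[C@@H]2[C@@H](C)C#C)N1
F3 | step 7 | ethyl 4-[(1R,5S,7R)-1-[(2R)-but-3-yn-2-yl]-6-azaspiro[4.5]decan-7-yl]-3-oxobutanoate | CCOC(=O)CC(=O)C[C@H]1CCC[C@]2(CCC[C@@H]2[C@@H](C)C#C)N1
F4 | step 7 | ethyl 2'-[(2R)-but-3-yn-2-yl]-8-oxooctahydrospiro[quinolizine-4,1'-cyclopentane]-7-carboxylate (C2 epimers) | CCOC(=O)C1C(=O)C[C@H]2CCC[C@]3(CCC[C@@H]3[C@@H](C)C#C)N2C1
F5 | step 7 | ethyl 2'-[(2R)-but-3-yn-2-yl]-8-hydroxyoctahydrospiro[quinolizine-4,1'-cyclopentane]-7-carboxylate (C2/C3 isomers) | CCOC(=O)C1C(O)C[C@H]2CCC[C@]3(CCC[C@@H]3[C@@H](C)C#C)N2C1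
F6 | step 7 | ethyl 2'-[(2R)-but-3-yn-2-yl]-8-(methylsulfonyloxy)octahydrospiro[quinolizine-4,1'-cyclopentane]-7-carboxylate | CCOC(=O)C1C(OS(C)(=O)=O)C[C@H]2CCC[C@]3(CCC[C@@H]3[C@@H](C)C#C)N2C1
F7 | step 12 | ethyl 2'-[(2R,6E)-9-[tert-butyl(dimethyl)silyl]oxy-7-chloro-5-oxonon-6-en-3-yn-2-yl]-1,2,3,6,9,9a-hexahydrospiro[quinolizine-4,1'-cyclopentane]-7-carboxylate | CCOC(=O)C1=CC[C@H]2CCC[C@]3(CCC[C@@H]3[C@@H](C)C#CC(=O)/C=C(/Cl)CCO[Si](C)(C)C(C)(C)C)N2C1
F8 | step 16 | C17 triisopropylsilyl ether of 22 | CCOC(=O)C1=CC[C@H]2CCC[C@]3(CCC[C@@H]3[C@@H](C)/C=C\[C@@H](O[Si](C(C)C)(C(C)C)C(C)C)/C=C(/Cl)CCO[Si](C)(C)C(C)(C)C)N2C1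
F9 | step 16 | C17 triisopropylsilyl ether of 23 (C21 alcohol) | CCOC(=O)C1=CC[C@H]2CCC[C@]3(CCC[C@@H]3[C@@H](C)/C=C\[C@@H](O[Si](C(C)C)(C(C)C)C(C)C)/C=C(/Cl)CCO)N2C1
F10 | step 16 | C17 triisopropylsilyl ether of seco acid 24 | OC(=O)C1=CC[C@H]2CCC[C@]3(CCC[C@@H]3[C@@H](C)/C=C\[C@@H](O[Si](C(C)C)(C(C)C)C(C)C)/C=C(/Cl)CCO)N2C1
F11 | step 16 | C17 triisopropylsilyl ether of 25 | C[C@H]1/C=C\[C@@H](O[Si](C(C)C)(C(C)C)C(C)C)/C=C(/Cl)CCOC(=O)C2=CC[C@H]3CCC[C@]4(CCC[C@H]14)N3C2
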